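**Route in one sentence:** ring A is made last, with all its substituents, by heating a 4-methoxy-4-(γ-pyron-2-yl)cyclobutenone (11), built from a semisquarate and the metalated ring B/ring C pyranone, so that a 4π-opening/6π-closure cascade converts the four-membered ring into the phenolic ring A.

## Structural features

- The target is a flavone: a γ-pyrone (ring C) fused through C4a–C8a to a benzene ring (ring A), with a 2,4-dimethoxyphenyl ring B on C2 and a methoxy group on C3.
- Ring A is pentasubstituted: C5–OH, C6–H, C7–OMe, C8–OMe, with C4a bonded to the C4 carbonyl and C8a to O1.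
- There is no stereocentre, so the whole problem is one of regiochemistry among six oxygen substituents, five methylated and one free.
- Fragile points are the γ-pyrone (opened by hydroxide or strong nucleophiles at C2) and the chelated C5–OH/C4=O pair. Under strong acid, 5-hydroxy-7,8-dioxygenated flavones can open and reclose ring C to the 5,6,7-isomers (Wessely–Moser rearrangement).
- The real difficulty is to build the 5,7,8-pattern of ring A unambiguously while leaving only the C5 oxygen unmethylated. Classical routes do this by selective demethylations.
- The key step exploits the fact that C5–OH is para to C8–OMe, with C6–H and C7–OMe between them and the pyranone bond C4a=C8a closing the ring. This is the substitution map of a thermal 4-alkenyl-4-methoxycyclobutenone ring expansion: ketone carbon to C5–OH, vinylic CH to C6, methoxyalkene carbon to C7, quaternary methoxy carbon to C8, and the alkene to C8a=C4a.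

## Logic of the disconnections

**14 ⇒ 11.** The C4a–C5 bond of ring A is cut, and C5 is folded back onto C8 so that C5, C6, C7 and C8 become the four-membered ring of 11. The reason is that 11 already carries each ring A substituent on the right carbon. The gain is that ring A, its free phenol and its two methoxy groups arise in one reagent-free isomerisation, with all regiochemistry held in σ-bonds. The demand is that the 4-methoxy group of 11 rotates outward on ring opening, and that 6π closure onto pyranone C5 is faster than bimolecular capture of the ketene.

**11 ⇒ 5 + 8.** The C8–C8a bond (cyclobutenone C4 to pyranone C6) and the O–CH3 bond of the tertiary ether are cut. The reason is that C8 is the more electrophilic carbonyl carbon of 8, and C8a is the only C–H of 5 next to the ring oxygen. The gain is a convergent union of the complete ring B/ring C unit with a four-carbon ring A precursor. The demand is site-selective metalation of 5 at C6, 1,2-addition to the correct carbonyl of 8, and O-methylation of the alkoxide before it is protonated.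

**8 ⇒ 6.** The C–H bond at the future C6 is traced back to a C–OMe bond of 6. The reason is that 6 is the commercial four-carbon unit and supplies the future C7 methoxy group unchanged. The gain is a symmetric starting material. The demand is mono-reduction and survival of the remaining vinylogous ester during acid-mediated loss of methanol.

**5 ⇒ 3 + 4.** The C2–C1' bond between ring C and ring B is cut. The reason is that a 2-bromo-γ-pyrone is a vinylogous acyl bromide, an excellent cross-coupling electrophile. The gain is two simple fragments. The demand is that coupling outruns hydrolytic displacement of bromide and protodeboronation of 4.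

**3 ⇒ 2 ⇒ 1.** The O–CH3 bond at C3 and then the C2–Br bond are cut. The reason is that the free enol of 1 directs the electrophile to C2, so bromination must come before methylation. The gain is a commercial hydroxypyranone. The demand is monobromination at C2 only.

## Other disconnections considered

**Alternative 1:** the plan that comes to mind first cuts ring C at O1–C2 and makes C2–C3 by aldol condensation.
- Forward: Claisen–Schmidt condensation of 1-(2-hydroxy-3,4,6-trimethoxyphenyl)ethan-1-one A1 with the ring B aldehyde gives chalcone A2. Algar–Flynn–Oyamada oxidative cyclisation gives flavonol A3, followed by O-methylation and chelation-directed 5-O-demethylation.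
- Grounds for preferring the chosen plan: the 6'-methoxy group of A2 twists the enone and is expected to divert the oxidative cyclisation towards the aurone (5-exo) manifold. A1 itself requires a regioselective mono-demethylation to fix the 5,7,8-pattern. The end game methylates all six oxygens only to remove one again under Lewis acid, the conditions under which Wessely–Moser scrambling is a concern. The chosen plan never has to tell one methoxy group from another and is no longer.

**Alternative 2:** a three-component carbonylative annulation that cuts C4–C4a, C3–C4 and O1–C2.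
- Forward: palladium-catalysed carbonylative Sonogashira coupling of 2-iodo-3,5,6-trimethoxyphenol A4 with carbon monoxide and the ring B arylacetylene, then 6-endo oxa-Michael closure to 5,7,8,2',4'-pentamethoxyflavone A5.
- Grounds for preferring the chosen plan: the key step leaves C3 as C–H, so the 3-methoxy group would need a late oxidation of a very electron-rich flavone and then methylation. A4 is a doubly ortho-substituted, pentasubstituted aryl iodide that is slow in oxidative addition and needs its own regiocontrolled synthesis. The 5-exo (aurone) closure competes. The selective 5-O-demethylation is still required. That is at least three operations more after the key step.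

**Alternative 3:** a Dötz benzannulation that cuts ring A at C5–C4a, C5–C6 and C7–C8.
- Forward: the Fischer carbene complex (CO)5Cr=C(OMe)(pyranonyl) A6, from the C6-lithiated ring B/ring C pyranone, Cr(CO)6 and O-methylation, is heated with methoxyethyne A7.
- Grounds for preferring the chosen plan: alkyne insertion places the substituent of a terminal alkyne next to the carbonyl-derived phenol carbon. The methoxy group would therefore be expected at C6, giving 5-hydroxy-3,6,8,2',4'-pentamethoxyflavone A8 and not the 7-methoxy target. The route also needs stoichiometric zerovalent chromium and an oxidative decomplexation that threatens the hydroquinone monoether. The chosen plan keeps the "ring A last" logic but fixes every position by connectivity.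

Key step: step 6

Remark on the chemistry: the target is achiral; the stereocentres of 7, 10, 11 and 13 are transient, form as racemates and are erased; 1, 4 and 6 are taken as commercial.

## Steps

Step 1
Reactants: 1 3-hydroxy-4H-pyran-4-one
Product: 2 2-bromo-3-hydroxy-4H-pyran-4-one
Conditions: NBS (1.0 equiv), MeCN, 0 °C → rt
Reagents that add atoms: N-bromosuccinimide, O=C1CCC(=O)N1Br
Why: Electrophilic bromination of the enolic hydroxypyranone at C2, the carbon ortho to the enol OH and next to the ring oxygen, which is the site where 3-hydroxy-4-pyranones take electrophiles (halogenation, Mannich reaction, hydroxyalkylation).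

Step 2
Reactants: 2 2-bromo-3-hydroxy-4H-pyran-4-one
Product: 3 2-bromo-3-methoxy-4H-pyran-4-one
Conditions: MeI, K2CO3, acetone, 50 °C
Reagents that add atoms: iodomethane, CI
Why: Williamson O-methylation of the acidic enolic OH; anhydrous carbonate should leave the vinylogous acyl bromide untouched.

Step 3
Reactants: 3 2-bromo-3-methoxy-4H-pyran-4-one; 4 (2,4-dimethoxyphenyl)boronic acid
Product: 5 2-(2,4-dimethoxyphenyl)-3-methoxy-4H-pyran-4-one
Conditions: Pd(OAc)2 (cat.), SPhos, K3PO4, toluene/H2O, 80 °C
Reagents that add atoms: none
Why: Suzuki–Miyaura coupling; the C2–Br bond of 3 is a vinylogous acyl bromide and should add readily to zerovalent palladium, and the biaryl phosphine copes with the ortho-methoxy, electron-rich boronic acid.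

Step 4
Reactants: 6 3,4-dimethoxycyclobut-3-ene-1,2-dione (dimethyl squarate)
Product: 8 3-methoxycyclobut-3-ene-1,2-dione, via hydroxycyclobutenone 7 (not isolated)
Conditions: LiAlH(OtBu)3 (1.05 equiv), THF, −78 °C; then 2 M HCl, CH2Cl2, 0 °C → rt (one flask)
Reagents that add atoms: water, O
Why: The hindered hydride reduces one carbonyl of the symmetric diester and stops, because the resulting alkoxide is part of a deactivated vinylogous ester. Acid then ionises carbinol 7 to a methoxy-stabilised cyclobutenyl cation that takes up water at the methoxy-bearing terminus and loses methanol (allylic transposition), the established route from squarate diesters to semisquarates.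

Step 5
Reactants: 5 2-(2,4-dimethoxyphenyl)-3-methoxy-4H-pyran-4-one; 8 3-methoxycyclobut-3-ene-1,2-dione
Product: 11 4-[6-(2,4-dimethoxyphenyl)-5-methoxy-4-oxo-4H-pyran-2-yl]-3,4-dimethoxycyclobut-2-en-1-one (racemic), via 6-lithiopyranone 9 (not isolated), via lithium cyclobutenolate 10 (not isolated)
Conditions: LiTMP (1.1 equiv; from n-BuLi, TMPH), THF, −78 °C; cannulate into 8 (1.2 equiv), THF, −78 °C; MeOTf (1.5 equiv), −78 → 0 °C
Reagents that add atoms: methyl trifluoromethanesulfonate, COS(=O)(=O)C(F)(F)F
Why: The hindered lithium amide should remove the C6–H of the γ-pyrone, the only C–H next to the ring oxygen (the site at which chromones and related 4-pyranones are metalated). Lithio species 9 then adds 1,2 to the ketone-like carbonyl of 8, the other carbonyl being deactivated as a vinylogous ester, as in organolithium additions to squarate esters. Alkoxide 10 is O-methylated in situ by the hard alkylating agent; the new quaternary centre is racemic and is erased in step 6.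

Step 6
Reactants: 11 4-[6-(2,4-dimethoxyphenyl)-5-methoxy-4-oxo-4H-pyran-2-yl]-3,4-dimethoxycyclobut-2-en-1-one (racemic)
Product: 14 5-hydroxy-3,7,8,2',4'-pentamethoxyflavone, via ring-opened dienylketene 12 (not isolated), via cyclohexadienone tautomer 13 (not isolated)
Conditions: p-xylene (0.01 M, degassed), 138 °C, Ar
Reagents that add atoms: none
Why: Heating opens the cyclobutenone of 11 by a conrotatory 4π electrocyclic cleavage of the C1–C4 bond to the dienylketene 12. The 4-methoxy group, a π-donor, rotates outward, so the pyranonyl group turns inward and ends Z to the ketene, which is the geometry that closure needs; this torquoselectivity is the one selectivity the step requires and the substrate secures it. The electrophilic ketene carbon then bonds to pyranone C5, the nucleophilic α-carbon of the vinylogous ester C6=C5, in a thermally allowed disrotatory 6π electrocyclisation that closes the six-membered ring A and gives 13; the other neighbour of C6 is the ring oxygen, so no second closure mode exists. Enolisation of the C4a–H of 13, driven by aromatisation of ring A, restoration of the γ-pyrone and the C5–OH···O=C4 hydrogen bond, gives 14. Every ring A substituent is placed by the σ-connectivity of 11 (ketone carbon to C5–OH, CH to C6, methoxyalkene carbon to C7, quaternary methoxy carbon to C8 next to C8a), so no methoxy group has to be distinguished from another. No stereocentre is formed in 14, and the centres of 11 and 13 are erased. The closest known reaction type is the thermal ring expansion of 4-aryl-, 4-heteroaryl- and 4-alkenyl-4-alkoxycyclobutenones to hydroquinone monoethers. High dilution in a dry, non-nucleophilic solvent should let the intramolecular closure outrun bimolecular capture of the monosubstituted ketene.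

## Compound list

1 | 3-hydroxy-4H-pyran-4-one | O=c1ccocc1O | starting material
2 | 2-bromo-3-hydroxy-4H-pyran-4-one | O=c1ccoc(Br)c1O | intermediate
3 | 2-bromo-3-methoxy-4H-pyran-4-one | COc1c(Br)occc1=O | intermediate
4 | (2,4-dimethoxyphenyl)boronic acid | COc1ccc(B(O)O)c(OC)c1 | starting material
5 | 2-(2,4-dimethoxyphenyl)-3-methoxy-4H-pyran-4-one | COc1ccc(-c2occc(=O)c2OC)c(OC)c1 | intermediate
6 | 3,4-dimethoxycyclobut-3-ene-1,2-dione (dimethyl squarate) | COC1=C(OC)C(=O)C1=O | starting material
7 | 4-hydroxy-2,3-dimethoxycyclobut-2-en-1-one (racemic) | COC1=C(OC)C(=O)C1O | intermediate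
8 | 3-methoxycyclobut-3-ene-1,2-dione | COC1=CC(=O)C1=O | intermediate
9 | [6-(2,4-dimethoxyphenyl)-5-methoxy-4-oxo-4H-pyran-2-yl]lithium | [Li]c1cc(=O)c(OC)c(-c2ccc(OC)cc2OC)o1 | intermediate
10 | lithium 1-[6-(2,4-dimethoxyphenyl)-5-methoxy-4-oxo-4H-pyran-2-yl]-2-methoxy-4-oxocyclobut-2-en-1-olate (racemic) | [Li]OC1(c2cc(=O)c(OC)c(-c3ccc(OC)cc3OC)o2)C(=O)C=C1OC | intermediate
11 | 4-[6-(2,4-dimethoxyphenyl)-5-methoxy-4-oxo-4H-pyran-2-yl]-3,4-dimethoxycyclobut-2-en-1-one (racemic) | COC1=CC(=O)C1(OC)c1cc(=O)c(OC)c(-c2ccc(OC)cc2OC)o1 | intermediate
12 | (3Z)-4-[6-(2,4-dimethoxyphenyl)-5-methoxy-4-oxo-4H-pyran-2-yl]-3,4-dimethoxybuta-1,3-dien-1-one | O=C=C/C(OC)=C(/OC)c1cc(=O)c(OC)c(-c2ccc(OC)cc2OC)o1 | intermediate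
13 | 2-(2,4-dimethoxyphenyl)-3,7,8-trimethoxy-4aH-chromene-4,5-dione (racemic) | COC1=CC(=O)C2C(=O)C(OC)=C(c3ccc(OC)cc3OC)OC2=C1OC | intermediate
14 | 2-(2,4-dimethoxyphenyl)-5-hydroxy-3,7,8-trimethoxy-4H-chromen-4-one (5-hydroxy-3,7,8,2',4'-pentamethoxyflavone) | COc1ccc(-c2oc3c(OC)c(OC)cc(O)c3c(=O)c2OC)c(OC)c1 | target

## Step count and least certain steps

Total step count: 6. Longest linear sequence: 5 steps (steps 1, 2, 3, 5 and 6); step 4 is a one-step branch.

**Step 6 (key step).**
- What may go wrong: the monosubstituted ketene terminus may be captured bimolecularly (dimerisation, addition of adventitious nucleophiles) faster than it closes, because the 6π closure transiently interrupts the cross-conjugation of the γ-pyrone. Partial inward rotation of the methoxy group would give a ketene geometry that cannot close.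
- Fallback: it sets out from 4, which stays the ring B donor, and comes back at 14; ring A/ring C are built classically.
  - Friedel–Crafts acylation of commercial 1,2,3,5-tetramethoxybenzene with methoxyacetyl chloride and AlCl3, with the usual cleavage of the crowded ortho-methoxy group, should give 1-(2-hydroxy-3,4,6-trimethoxyphenyl)-2-methoxyethan-1-one F1.
  - Condensation with N,N-dimethylformamide dimethyl acetal closes ring C to 3,5,7,8-tetramethoxy-4H-chromen-4-one F2.
  - Deprotonation at C2 (the only pyranone C–H, flanked by ring oxygen and the 3-methoxy group) with lithium diisopropylamide at −78 °C and an iodine quench gives 2-iodo-3,5,7,8-tetramethoxy-4H-chromen-4-one F3.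
  - Suzuki–Miyaura coupling of F3 with 4 gives 2-(2,4-dimethoxyphenyl)-3,5,7,8-tetramethoxy-4H-chromen-4-one F4.
  - BCl3 in CH2Cl2 at low temperature removes the chelated 5-O-methyl group and returns to 14.

**Step 5.**
- What may go wrong: competing deprotonation at C5 (directed by the carbonyl) followed by β-elimination and ring cleavage; self-addition of the lithiated pyranone to unmetalated 5; methylation of the pyranone carbonyl oxygen by excess methyl triflate.
- Fallback: it sets out from 5 and comes back at 11, separating metalation from C–C bond formation.
  - Zincation with the mild amide base TMPZnCl·LiCl (the zinc species neither eliminates nor adds to carbonyl groups) and iodolysis should give 2-(2,4-dimethoxyphenyl)-6-iodo-3-methoxy-4H-pyran-4-one F5, which can be purified so that the site of metalation is fixed.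
  - Iodine–magnesium exchange with iPrMgCl·LiCl at −78 °C and addition of the resulting organomagnesium species to 8 gives the carbinol 4-[6-(2,4-dimethoxyphenyl)-5-methoxy-4-oxo-4H-pyran-2-yl]-4-hydroxy-3-methoxycyclobut-2-en-1-one F6.
  - O-methylation with MeI and Ag2O leads to 11.

**Step 4.**
- What may go wrong: hydrolysis of the vinylogous methyl ester of 8 in the aqueous acid, and over-reduction of 6.
- Fallback: it sets out from 6 and comes back at 8, accepting the hydrolysis. After the same reduction, 7 is hydrolysed completely in aqueous HCl to the stable, crystalline 3-hydroxycyclobut-3-ene-1,2-dione (semisquaric acid) F7. F7 is then re-esterified with trimethyl orthoformate in methanol, the standard way of esterifying squaric acids, to give 8.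

**Step 3.**
- What may go wrong: protodeboronation of the electron-rich, ortho-methoxy boronic acid, and hydrolytic displacement of the vinylogous acyl bromide by the aqueous base.
- Fallback: it sets out from 3 and comes back at 5, using a water-free and base-free coupling. (2,4-Dimethoxyphenyl)zinc chloride F8, from commercial 1-bromo-2,4-dimethoxybenzene by bromine–lithium exchange and ZnCl2, is coupled with 3 in a Negishi reaction catalysed by Pd(PPh3)4 (zerovalent palladium) in THF.

## Further compounds

F1 | step 6 | 1-(2-hydroxy-3,4,6-trimethoxyphenyl)-2-methoxyethan-1-one | COCC(=O)c1c(O)c(OC)c(OC)cc1OC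
F2 | step 6 | 3,5,7,8-tetramethoxy-4H-chromen-4-one | COc1coc2c(OC)c(OC)cc(OC)c2c1=O
F3 | step 6 | 2-iodo-3,5,7,8-tetramethoxy-4H-chromen-4-one | COc1c(I)oc2c(OC)c(OC)cc(OC)c2c1=O
F4 | step 6 | 2-(2,4-dimethoxyphenyl)-3,5,7,8-tetramethoxy-4H-chromen-4-one | COc1ccc(-c2oc3c(OC)c(OC)cc(OC)c3c(=O)c2OC)c(OC)c1
F5 | step 5 | 2-(2,4-dimethoxyphenyl)-6-iodo-3-methoxy-4H-pyran-4-one | COc1ccc(-c2oc(I)cc(=O)c2OC)c(OC)c1
F6 | step 5 | 4-[6-(2,4-dimethoxyphenyl)-5-methoxy-4-oxo-4H-pyran-2-yl]-4-hydroxy-3-methoxycyclobut-2-en-1-one (racemic) | COC1=CC(=O)C1(O)c1cc(=O)c(OC)c(-c2ccc(OC)cc2OC)o1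
F7 | step 4 | 3-hydroxycyclobut-3-ene-1,2-dione (semisquaric acid) | OC1=CC(=O)C1=O
F8 | step 3 | (2,4-dimethoxyphenyl)zinc chloride | COc1ccc([Zn]Cl)c(OC)c1
A1 | alternative 1 | 1-(2-hydroxy-3,4,6-trimethoxyphenyl)ethan-1-one | CC(=O)c1c(O)c(OC)c(OC)cc1OC
A2 | alternative 1 | (E)-3-(2,4-dimethoxyphenyl)-1-(2-hydroxy-3,4,6-trimethoxyphenyl)prop-2-en-1-one | COc1ccc(/C=C/C(=O)c2c(O)c(OC)c(OC)cc2OC)c(OC)c1
A3 | alternative 1 | 2-(2,4-dimethoxyphenyl)-3-hydroxy-5,7,8-trimethoxy-4H-chromen-4-one | COc1ccc(-c2oc3c(OC)c(OC)cc(OC)c3c(=O)c2O)c(OC)c1
A4 | alternative 2 | 2-iodo-3,5,6-trimethoxyphenol | COc1cc(OC)c(OC)c(O)c1I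
A5 | alternative 2 | 2-(2,4-dimethoxyphenyl)-5,7,8-trimethoxy-4H-chromen-4-one | COc1ccc(-c2cc(=O)c3c(OC)cc(OC)c(OC)c3o2)c(OC)c1
A6 | alternative 3 | pentacarbonyl{[6-(2,4-dimethoxyphenyl)-5-methoxy-4-oxo-4H-pyran-2-yl](methoxy)methylidene}chromium, (CO)5Cr=C(OMe)(pyranonyl) | COC(=[Cr](=C=O)(=C=O)(=C=O)(=C=O)=C=O)c1cc(=O)c(OC)c(-c2ccc(OC)cc2OC)o1
A7 | alternative 3 | methoxyethyne | COC#C
A8 | alternative 3 | 2-(2,4-dimethoxyphenyl)-5-hydroxy-3,6,8-trimethoxy-4H-chromen-4-one | COc1ccc(-c2oc3c(OC)cc(OC)c(O)c3c(=O)c2OC)c(OC)c1
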